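**Retrosynthetic overview** (guaianolide numbering: C1–C5 cyclopentane; C5–C10 and C1 cycloheptane; C6/C7/C11/C12 lactone with C13 methylene; C4–O–C14H=C10 bridge; C15H2OH)
1. The cycloheptane is opened last, at C9–C10: C10 is the β-carbon of the cyclic enol ether O–C14H=C10 (the 2-oxabicyclo[3.2.1]octene ring) and C9 is the carbinol carbon on it, so a C10 alkenyl iodide and a C9 aldehyde, steered by the C8 acyloxy group, close the ring by Ni/Cr coupling.
2. Lactone: C6–C7 bond and ring from a 2-alkoxycarbonyl allylboronate (C7–C9, C11–C13, O8 ester already in place) and the C6 aldehyde of the oxabicycle.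
3. Oxygen bridge: cleavage of the cyclopentene of a cis-bicyclo[3.3.0]octene; the endo tertiary C4 hydroxyl captures C14 as a bridged lactol, later dehydrated to the enol ether and iodinated at C10.
4. Diquinane: asymmetric epoxidation of cycloocta-1,3-diene, transannular carbenoid insertion, oxidation, exo delivery of C15.
5. Order of ring closure: cyclopentane (with a temporary cyclopentene) → dihydropyran (as lactol) → lactone → cycloheptane.

Key step: step 15

Assumption: the enantiomers of the manganese–salen catalyst (step 1) and of ProPhenol (step 7) named below are taken to give the sense of induction drawn, by analogy with indene epoxidation and with simple aldehydes; if the sense is opposite, the mirror-image catalyst is used.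

**Route**

Step 1
Reactants: 1 (1Z,3Z)-cycloocta-1,3-diene
Product: 2 (1R,8S)-9-oxabicyclo[6.1.0]non-2-ene
Conditions: (R,R)-N,N'-bis(3,5-di-tert-butylsalicylidene)-1,2-cyclohexanediaminomanganese chloride (5 mol %), NaOCl (aq, pH 11), 4-phenylpyridine N-oxide, CH2Cl2, 0 °C
Reagents that add atoms: sodium hypochlorite [Na+].[O-]Cl
Why: Jacobsen–Katsuki epoxidation of a cis-disubstituted conjugated alkene, in which side-on approach to the oxo-manganese species (pentavalent manganese) sets both epoxide centres, and the vinyl epoxide formed is less electron-rich than the diene so that monoepoxidation should prevail.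

Step 2
Reactants: 2 (1R,8S)-9-oxabicyclo[6.1.0]non-2-ene
Product: 4 (1S,2S,5S)-bicyclo[3.3.0]oct-7-en-2-ol (cis-fused; endo hydroxyl), via C1-lithiated epoxide 3 (not isolated)
Conditions: LiNEt2 (2.5 equiv; from Et2NH and n-BuLi), Et2O–hexane, reflux; then H2O
Reagents that add atoms: none
Why: Base-promoted transannular epoxide rearrangement (α-lithiation at the allylic epoxide carbon, then carbenoid insertion into the C–H bond across the ring), which is stereospecific and so carries the epoxide configuration into both ring-fusion carbons and the carbinol.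

Step 3
Reactants: 4 (1S,2S,5S)-bicyclo[3.3.0]oct-7-en-2-ol
Product: 5 (1S,5S)-bicyclo[3.3.0]oct-7-en-2-one
Conditions: Dess–Martin periodinane, NaHCO3, CH2Cl2, 0 °C
Reagents that add atoms: none
Why: Dess–Martin oxidation of a secondary alcohol under buffered, non-enolising conditions that should keep the β,γ-alkene out of conjugation; no stereocentre is formed.

Step 4
Reactants: 5 (1S,5S)-bicyclo[3.3.0]oct-7-en-2-one
Product: 7 (1S,2S,5S)-spiro[bicyclo[3.3.0]oct-7-ene-2,2'-oxirane] (oxirane oxygen endo; CH2 exo), via sulfonium betaine 6 (not isolated)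
Conditions: trimethylsulfonium iodide, n-BuLi, THF, −10 °C; then 5, −78 → 0 °C
Reagents that add atoms: trimethylsulfonium iodide C[S+](C)C.[I-]
Why: Corey–Chaykovsky epoxidation, in which the unstabilised sulfonium ylide adds irreversibly to the exo (convex) face of the cis-fused ketone, so that C15 ends exo and the oxygen endo, cis to both ring-fusion bonds of the cyclopentene (the C4 configuration of the target).

Step 5
Reactants: 7 (1S,2S,5S)-spiro[bicyclo[3.3.0]oct-7-ene-2,2'-oxirane]
Product: 8 (1S,2S,5S)-2-{[(4-methoxyphenyl)methoxy]methyl}bicyclo[3.3.0]oct-7-en-2-ol (hydroxyl endo)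
Conditions: 4-methoxybenzyl alcohol, NaH, DMF, 60 °C; then aq. NH4Cl
Reagents that add atoms: 4-methoxybenzyl alcohol COc1ccc(CO)cc1
Why: SN2 opening of a 2,2-disubstituted epoxide by an alkoxide at its unhindered CH2 carbon (C15), which leaves the C4–O bond and the C4 configuration untouched.

Step 6
Reactants: 8 (1S,2S,5S)-2-{[(4-methoxyphenyl)methoxy]methyl}bicyclo[3.3.0]oct-7-en-2-ol
Product: 11 (1S,5S,8R)-3-hydroxy-1-{[(4-methoxyphenyl)methoxy]methyl}-2-oxabicyclo[3.2.1]octane-8-carbaldehyde (formyl syn to the O2–C3–C4 bridge; anomers at C3), via cis-diol 9 (not isolated), via dialdehyde 10 (not isolated)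
Conditions: OsO4 (2 mol %), NaIO4, 2,6-lutidine, dioxane–H2O, rt
Reagents that add atoms: osmium tetroxide O=[Os](=O)(=O)=O; sodium periodate [Na+].[O-]I(=O)(=O)=O
Why: Lemieux–Johnson cleavage of the cyclopentene, after which the C14 aldehyde is captured by the cis tertiary C4 hydroxyl as the six-membered bridged lactol (C6 could only give a four-membered ring; its further internal hemiacetal is reversible), so the two carbonyls are differentiated and the former cis ring fusion fixes C5 with C6 syn to the oxygen bridge.

Step 7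
Reactants: 12 (tert-butyldimethylsilyloxy)acetaldehyde; 13 methyl propiolate
Product: 15 methyl (4S)-5-[(tert-butyldimethylsilyl)oxy]-4-hydroxypent-2-ynoate, via methylzinc alkynylide 14 (not isolated)
Conditions: (S,S)-ProPhenol (10 mol %), Me2Zn, Ph3PO (20 mol %), toluene, 4 °C; then aq. NH4Cl
Reagents that add atoms: none
Why: ProPhenol–zinc catalysed enantioselective alkynylation of an aldehyde with methyl propiolate, in which the dinuclear zinc complex delivers the alkynylide to one aldehyde face and so sets C8.

Step 8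
Reactants: 15 methyl (4S)-5-[(tert-butyldimethylsilyl)oxy]-4-hydroxypent-2-ynoate; 16 (2R)-2-methylbutanoic acid
Product: 17 methyl (4S)-5-[(tert-butyldimethylsilyl)oxy]-4-{[(2R)-2-methylbutanoyl]oxy}pent-2-ynoate
Conditions: DCC, DMAP (5 mol %), CH2Cl2, 0 °C
Reagents that add atoms: none
Why: Steglich esterification, which places the (R)-2-methylbutanoate on O8 while it is the only hydroxyl present; at low DMAP loading the acid stereocentre should not epimerise.

Step 9
Reactants: 17 methyl (4S)-5-[(tert-butyldimethylsilyl)oxy]-4-{[(2R)-2-methylbutanoyl]oxy}pent-2-ynoate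
Product: 19 methyl (2Z,4S)-5-[(tert-butyldimethylsilyl)oxy]-4-{[(2R)-2-methylbutanoyl]oxy}-2-[(4,4,5,5-tetramethyl-1,3,2-dioxaborolan-2-yl)methyl]pent-2-enoate (C4 substituent trans to CH2B), via alkenylalane 18 (not isolated)
Conditions: DIBAL-H, HMPA, THF, 0 °C; then ICH2Bpin, 0 °C → rt
Reagents that add atoms: 2-(iodomethyl)-4,4,5,5-tetramethyl-1,3,2-dioxaborolane ICB1OC(C)(C)C(C)(C)O1
Why: Conjugate hydroalumination of the ynoate (syn addition of H and Al) followed by alkylation of the α-aluminated acrylate with the iodomethylboronate, the established route to 2-alkoxycarbonyl allylboronates, which places the C8 carbon trans to the CH2B group.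

Step 10
Reactants: 11 lactol aldehyde (see step 6); 19 allylboronate (see step 9)
Product: 21 6,7-trans α-methylene-γ-butyrolactone carrying at C7 the (S)-CH[O-(R)-2-methylbutanoyl]CH2OTBS chain and at C6 the bicyclic lactol (configuration at C1, C4, C5, C6, C7, C8 as in the target), via homoallylic borate 20 (not isolated)
Conditions: toluene, 90 °C, 48 h
Reagents that add atoms: none
Why: Thermal 2-alkoxycarbonyl allylboration with lactonisation in the flask, where the chair transition state of the boronate with C8 trans to CH2B gives the anti adduct and hence the trans lactone; the boron-bound carbonyl oxygen should point away from the oxygen bridge so that C7 attacks C6 on the face remote from the quaternary C4, and the boronate should react on the alkene face anti to its C9 carbon with H8 eclipsing the alkene (allylic 1,3-strain), so both preferences are expected to lead to the C6, C7, C8 configuration of the target.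

Step 11
Reactants: 21 lactone lactol (see step 10)
Product: 23 enol ether lactone (C14H=C10H–O–C4; otherwise as 21), via anomeric mesylate 22 (not isolated)
Conditions: MsCl, Et3N, CH2Cl2, 0 °C → reflux
Reagents that add atoms: none
Why: Glycal-type dehydration of a 2-deoxy lactol by mesylation and elimination through the oxocarbenium ion with loss of H10, the standard lactol-to-enol-ether conversion; no stereocentre is touched.

Step 12
Reactants: 23 enol ether lactone
Product: 24 C10 iodide of 23 (O–C14H=C10(I)–C1)
Conditions: N-iodosuccinimide, AgNO3 (20 mol %), MeCN, 60 °C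
Reagents that add atoms: N-iodosuccinimide O=C1CCC(=O)N1I
Why: Electrophilic iodination of the enol ether at its β-carbon C10 followed by loss of H10 from the iodo-oxocarbenium ion, the known route to 2-iodoglycals; the electron-poor methylene lactone should be inert.

Step 13
Reactants: 24 C10 iodide
Product: 25 C9 primary alcohol (TBS removed; otherwise as 24)
Conditions: HF·pyridine, pyridine, THF, 0 °C → rt
Reagents that add atoms: none
Why: Fluoride cleavage of the primary silyl ether under buffered conditions that should spare the iodo enol ether, the esters and the 4-methoxybenzyl ether.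

Step 14
Reactants: 25 C9 primary alcohol
Product: 26 C9 aldehyde (α-acyloxy aldehyde; otherwise as 25), used at once
Conditions: Dess–Martin periodinane, NaHCO3, CH2Cl2, 0 °C
Reagents that add atoms: none
Why: Dess–Martin oxidation of a primary alcohol under neutral conditions chosen to avoid epimerisation at C8 and acyl migration.

Step 15
Reactants: 26 C9 aldehyde bearing the C10 iodide
Product: 28 15-O-(4-methoxybenzyl) ether of the target (all rings closed; 9-acetate), via chromium alkoxide 27 (not isolated)
Conditions: CrCl2 (8 equiv), NiCl2 (2 mol %), DMSO–THF, rt, 2 mM; then Ac2O, pyridine, DMAP, 0 °C → rt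
Reagents that add atoms: acetic anhydride CC(=O)OC(C)=O
Why: Zerovalent nickel inserts into the C10–iodine bond, the alkenyl group passes to trivalent chromium and the alkenylchromium adds to the C9 aldehyde, after which the chromium alkoxide is acetylated in the same flask. The closest known reaction type is the intramolecular Nozaki–Hiyama–Kishi coupling of alkenyl iodides with aldehydes used for medium and large carbocycles. The cycloheptane (C1, C5, C6, C7, C8, C9, C10) closes in the 7-exo-trig mode, the carbonyl oxygen staying outside the new ring. The new stereocentre C9 is controlled by the C8 acyloxy group: the aldehyde should react in the conformer with C9=O antiperiplanar to the C8–O bond (Cornforth dipole minimisation), and because C10 is tied to C7 through the forming ring it can reach only the carbonyl face that places O9 trans to O8. The step needs chemoselectivity for the aldehyde over the methylene lactone and the two esters, which is inherent to organochromium reagents, and retention of the allylic oxygen next to the enol ether, which the neutral medium and the trapping as acetate before work-up should secure.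

Step 16
Reactants: 28 15-O-(4-methoxybenzyl) ether of the target
Product: 29 target CNP0013863.3
Conditions: DDQ, CH2Cl2–pH 7 buffer, 0 °C
Reagents that add atoms: none
Why: Oxidative cleavage of the 4-methoxybenzyl ether (hydride abstraction, then hydrolysis of the oxocarbenium ion), which frees the C15 hydroxyl without acid or base so that the allylic acetate on the enol ether and the methylene lactone should persist.

**Compound list**
1 | (1Z,3Z)-cycloocta-1,3-diene | C1=CC=CCCCC1 | starting material
2 | (1R,8S)-9-oxabicyclo[6.1.0]non-2-ene | [C@@H]1(O2)[C@H]2C=CCCCC1 | intermediate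
3 | 1-lithio derivative of 2 (lithium on the allylic epoxide carbon, configuration retained) | [C@@H]1(O2)[C@@]2([Li])C=CCCCC1 | intermediate (not isolated)
4 | (1S,2S,5S)-bicyclo[3.3.0]oct-7-en-2-ol (cis-fused, endo OH) | O[C@H]1CC[C@H]2CC=C[C@@H]12 | intermediate
5 | (1S,5S)-bicyclo[3.3.0]oct-7-en-2-one | O=C1CC[C@H]2CC=C[C@@H]12 | intermediate
6 | (1S,2S,5S)-2-[(dimethylsulfonio)methyl]bicyclo[3.3.0]oct-7-en-2-olate (oxygen endo) | C[S+](C)C[C@]1([O-])CC[C@H]2CC=C[C@@H]12 | intermediate (not isolated)
7 | (1S,2S,5S)-spiro[bicyclo[3.3.0]oct-7-ene-2,2'-oxirane] (oxygen endo) | O1C[C@@]12CC[C@H]3CC=C[C@@H]23 | intermediate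
8 | (1S,2S,5S)-2-{[(4-methoxyphenyl)methoxy]methyl}bicyclo[3.3.0]oct-7-en-2-ol | COc1ccc(COC[C@]2(O)CC[C@H]3CC=C[C@@H]23)cc1 | intermediate
9 | 7,8-cis-diol of 8 (both hydroxyls on the exo face) | COc1ccc(COC[C@]2(O)CC[C@H]3C[C@H](O)[C@H](O)[C@@H]23)cc1 | intermediate (not isolated)
10 | 2-formyl-3-(2-oxoethyl)-1-{[(4-methoxyphenyl)methoxy]methyl}cyclopentan-1-ol (hydroxyl, formyl and oxoethyl all cis) | COc1ccc(COC[C@]2(O)CC[C@@H](CC=O)[C@H]2C=O)cc1 | intermediate (not isolated)
11 | (1S,5S,8R)-3-hydroxy-1-{[(4-methoxyphenyl)methoxy]methyl}-2-oxabicyclo[3.2.1]octane-8-carbaldehyde (8-formyl syn to the oxygen bridge) | C1C(O)O[C@@]3(COCc4ccc(OC)cc4)CC[C@@H]1[C@H]3C=O | intermediate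
12 | (tert-butyldimethylsilyloxy)acetaldehyde | CC(C)(C)[Si](C)(C)OCC=O | starting material
13 | methyl propiolate | C#CC(=O)OC | starting material
14 | methyl 3-(methylzincio)prop-2-ynoate | C[Zn]C#CC(=O)OC | intermediate (not isolated)
15 | methyl (4S)-5-[(tert-butyldimethylsilyl)oxy]-4-hydroxypent-2-ynoate | COC(=O)C#C[C@H](O)CO[Si](C)(C)C(C)(C)C | intermediate
16 | (2R)-2-methylbutanoic acid | CC[C@@H](C)C(O)=O | starting material
17 | methyl (4S)-5-[(tert-butyldimethylsilyl)oxy]-4-{[(2R)-2-methylbutanoyl]oxy}pent-2-ynoate | COC(=O)C#C[C@H](OC(=O)[C@H](C)CC)CO[Si](C)(C)C(C)(C)C | intermediate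
18 | methyl (4S)-2-(diisobutylalumanyl)-5-[(tert-butyldimethylsilyl)oxy]-4-{[(2R)-2-methylbutanoyl]oxy}pent-2-enoate (Al cis to H3) | COC(=O)/C([Al](CC(C)C)CC(C)C)=C\[C@H](OC(=O)[C@H](C)CC)CO[Si](C)(C)C(C)(C)C | intermediate (not isolated)
19 | methyl (2Z,4S)-5-[(tert-butyldimethylsilyl)oxy]-4-{[(2R)-2-methylbutanoyl]oxy}-2-[(4,4,5,5-tetramethyl-1,3,2-dioxaborolan-2-yl)methyl]pent-2-enoate | COC(=O)/C(CB1OC(C)(C)C(C)(C)O1)=C\[C@H](OC(=O)[C@H](C)CC)CO[Si](C)(C)C(C)(C)C | intermediate
20 | open-chain allylboration adduct: methyl 2-methylidene ester with C6–O–Bpin, C6/C7 anti, lactol intact | COC(=O)C(=C)[C@H]([C@H](OC(=O)[C@H](C)CC)CO[Si](C)(C)C(C)(C)C)[C@H](OB3OC(C)(C)C(C)(C)O3)[C@@H]1[C@@H]2CC(O)O[C@@]1(COCc4ccc(OC)cc4)CC2 | intermediate (not isolated)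
21 | 6,7-trans α-methylene-γ-butyrolactone with C8 ester, C9 OTBS and the C14 lactol (configuration at C1, C4, C5, C6, C7, C8 as in the target) | C=C1C(=O)O[C@@H]([C@H]1[C@H](OC(=O)[C@H](C)CC)CO[Si](C)(C)C(C)(C)C)[C@@H]1[C@@H]2CC(O)O[C@@]1(COCc3ccc(OC)cc3)CC2 | intermediate
22 | C14 methanesulfonate of 21 | C=C1C(=O)O[C@@H]([C@H]1[C@H](OC(=O)[C@H](C)CC)CO[Si](C)(C)C(C)(C)C)[C@@H]1[C@@H]2CC(OS(C)(=O)=O)O[C@@]1(COCc3ccc(OC)cc3)CC2 | intermediate (not isolated)
23 | enol ether lactone (2-oxabicyclo[3.2.1]oct-3-ene; otherwise as 21) | C=C1C(=O)O[C@@H]([C@H]1[C@H](OC(=O)[C@H](C)CC)CO[Si](C)(C)C(C)(C)C)[C@@H]1[C@@H]2C=CO[C@@]1(COCc3ccc(OC)cc3)CC2 | intermediate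
24 | C10 iodide of 23 | C=C1C(=O)O[C@@H]([C@H]1[C@H](OC(=O)[C@H](C)CC)CO[Si](C)(C)C(C)(C)C)[C@@H]1[C@@H]2C(I)=CO[C@@]1(COCc3ccc(OC)cc3)CC2 | intermediate
25 | C9 alcohol (desilylated 24) | C=C1C(=O)O[C@@H]([C@H]1[C@H](OC(=O)[C@H](C)CC)CO)[C@@H]1[C@@H]2C(I)=CO[C@@]1(COCc3ccc(OC)cc3)CC2 | intermediate
26 | C9 aldehyde (seco precursor of the cycloheptane) | C=C1C(=O)O[C@@H]([C@H]1[C@H](OC(=O)[C@H](C)CC)C=O)[C@@H]1[C@@H]2C(I)=CO[C@@]1(COCc3ccc(OC)cc3)CC2 | intermediate
27 | dichlorochromium alkoxide of the cyclised C9 alcohol (trivalent chromium) | C=C1C(=O)O[C@H]2[C@H]1[C@H](OC(=O)[C@H](C)CC)[C@@H](O[Cr](Cl)Cl)C1=CO[C@@]3(COCc4ccc(OC)cc4)CC[C@@H]1[C@@H]23 | intermediate (not isolated)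
28 | 15-O-(4-methoxybenzyl) ether of the target | C=C1C(=O)O[C@H]2[C@H]1[C@H](OC(=O)[C@H](C)CC)[C@@H](OC(C)=O)C1=CO[C@@]3(COCc4ccc(OC)cc4)CC[C@@H]1[C@@H]23 | intermediate
29 | CNP0013863.3 | C=C1C(=O)O[C@H]2[C@H]1[C@H](OC(=O)[C@H](C)CC)[C@@H](OC(C)=O)C1=CO[C@@]3(CO)CC[C@@H]1[C@@H]23 | target

**Step count**
Total: 16 steps. Longest linear sequence: 13 steps (1–6, then 10–16).

**Steps most likely to fail, with fallbacks**

Step 15 (key step). The risk is attack on the other face of the C9 carbonyl, or protonolysis of the alkenylchromium before the ring closes. The fallback sets out from 26 and comes back at 28. The coupling is run without acetic anhydride, and the cyclised alcohols, the 9-epimeric alcohol F1 and the alcohol with the target configuration F3, are oxidised together (MnO2 or Dess–Martin periodinane) to the enone F2, a vinylogous ester in which C9 is trigonal. Corey–Bakshi–Shibata reduction, using the oxazaborolidine enantiomer that delivers hydride to the face giving the 8,9-trans product, should give the alcohol F3 under reagent control; acetylation (Ac2O, pyridine, DMAP) then gives 28. Stereocontrol is thus moved from the carbon–carbon bond formation to a ketone reduction.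

Step 10. The risks are a slow reaction of the hindered C6 aldehyde, competing reaction of the C14 carbonyl of the open lactol, and a mismatch between the facial preferences of aldehyde and boronate. The fallback sets out from 11 and comes back at 23, and builds the lactone in two carbon–carbon bond formations. Zinc-mediated Barbier allylation–lactonisation with methyl 2-(bromomethyl)acrylate gives the C7-unsubstituted methylene lactone F4. Bromine addition gives the dibromide F5, and triethylamine then gives the 3-(bromomethyl)butenolide F6; this is done while C14 is still a lactol, which tolerates bromine. Dehydration as in step 11 gives the enol ether F7. CrCl2-mediated Nozaki–Hiyama allylation of aldehyde 12 joins C8 to C7 on the butenolide face anti to the C6 substituent (trans lactone) and restores the exocyclic methylene, giving the C8 alcohol F8. Esterification with acid 16 (DCC, DMAP) returns 23; if C8 forms with the other configuration, Mitsunobu esterification with 16 would be used instead.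

Step 9. The risk is loss of chemoselectivity: attack of the aluminium hydride on the 2-methylbutanoate or on the propargylic C–O bond. The fallback sets out from 15 and comes back at 23, and postpones the acylation. Alcohol 15 is silylated (TESCl, imidazole) to the triethylsilyl ether F9, and hydroalumination with iodomethylboronate trapping gives the boronate F10. Allylboration of 11 gives the lactone lactol F11, dehydration as in step 11 gives the enol ether F12, and selective removal of the secondary triethylsilyl group (HF·pyridine, pyridine, 0 °C) gives the C8 alcohol F8. Esterification with acid 16 (DCC, DMAP) returns 23.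

**Further compounds**
F1 | step 15 | 9-epimer of the cyclised alcohol (15-O-PMB) | C=C1C(=O)O[C@H]2[C@H]1[C@H](OC(=O)[C@H](C)CC)[C@H](O)C1=CO[C@@]3(COCc4ccc(OC)cc4)CC[C@@H]1[C@@H]23
F2 | step 15 | C9 ketone (enone conjugated with the enol ether; 15-O-PMB) | C=C1C(=O)O[C@H]2[C@H]1[C@H](OC(=O)[C@H](C)CC)C(=O)C1=CO[C@@]3(COCc4ccc(OC)cc4)CC[C@@H]1[C@@H]23
F3 | step 15 | cyclised C9 alcohol with the target configuration (15-O-PMB) | C=C1C(=O)O[C@H]2[C@H]1[C@H](OC(=O)[C@H](C)CC)[C@@H](O)C1=CO[C@@]3(COCc4ccc(OC)cc4)CC[C@@H]1[C@@H]23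
F4 | step 10 | α-methylene-γ-butyrolactone at C6 without C7 substituent, C14 lactol | C=C1C(=O)O[C@@H](C1)[C@@H]1[C@@H]2CC(O)O[C@@]1(COCc3ccc(OC)cc3)CC2
F5 | step 10 | dibromide of F4 (Br on C11 and C13) | O=C1O[C@@H](CC1(Br)CBr)[C@@H]1[C@@H]2CC(O)O[C@@]1(COCc3ccc(OC)cc3)CC2
F6 | step 10 | 3-(bromomethyl)butenolide, C14 lactol | O=C1O[C@@H](C=C1CBr)[C@@H]1[C@@H]2CC(O)O[C@@]1(COCc3ccc(OC)cc3)CC2
F7 | step 10 | 3-(bromomethyl)butenolide, enol ether | O=C1O[C@@H](C=C1CBr)[C@@H]1[C@@H]2C=CO[C@@]1(COCc3ccc(OC)cc3)CC2
F8 | step 10 | C8 alcohol of 23 (free O8–H, C9 OTBS) | C=C1C(=O)O[C@@H]([C@H]1[C@H](O)CO[Si](C)(C)C(C)(C)C)[C@@H]1[C@@H]2C=CO[C@@]1(COCc3ccc(OC)cc3)CC2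
F9 | step 9 | methyl (4S)-5-[(tert-butyldimethylsilyl)oxy]-4-[(triethylsilyl)oxy]pent-2-ynoate | COC(=O)C#C[C@H](O[Si](CC)(CC)CC)CO[Si](C)(C)C(C)(C)C
F10 | step 9 | O8-triethylsilyl analogue of boronate 19 | COC(=O)/C(CB1OC(C)(C)C(C)(C)O1)=C\[C@H](O[Si](CC)(CC)CC)CO[Si](C)(C)C(C)(C)C
F11 | step 9 | O8-triethylsilyl analogue of lactone lactol 21 | C=C1C(=O)O[C@@H]([C@H]1[C@H](O[Si](CC)(CC)CC)CO[Si](C)(C)C(C)(C)C)[C@@H]1[C@@H]2CC(O)O[C@@]1(COCc3ccc(OC)cc3)CC2
F12 | step 9 | O8-triethylsilyl analogue of enol ether 23 | C=C1C(=O)O[C@@H]([C@H]1[C@H](O[Si](CC)(CC)CC)CO[Si](C)(C)C(C)(C)C)[C@@H]1[C@@H]2C=CO[C@@]1(COCc3ccc(OC)cc3)CC2
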